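The constants used here are made up; what happens was integrated by code.

4 questions are asked of 3 flasks that differ in how starting material and reagent go in.

    starting material + reagent + catalyst → catalyst + target (k1 = 29000 M⁻² s⁻¹)
    2 reagent → self-condensation product (k2 = 0.16 M⁻¹ s⁻¹)
    starting material + reagent → uncatalysed product (k3 = 0.80 M⁻¹ s⁻¹)

| flask | starting material | reagent | catalyst | time | remark |
|---|---|---|---|---|---|
| autumn | 0.016 M (fed, over 30 s) | 0.0480 M | 32 µM | 40 s | all else is in the flask from the start; the feed brings no volume worth counting |
| noon | 0.016 M | 0.0480 M | 32 µM | 40 s | everything together at the start |
| winter | 0.016 M | 0.0480 M (fed, over 30 s) | 32 µM | 40 s | all else is in the flask from the start; the feed brings no volume worth counting |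

- where a step has two of a species, its rate is k times that concentration squared, and two are used at each turn
- run time (autumn): 40 s

* which flask leads in share of target in target plus uncatalysed product ("all alike" within 1.5 percentage points) (autumn / noon / winter / all alike)
* share of target in target plus uncatalysed product at the end, autumn
* share of target in target plus uncatalysed product at the end, noon
* share of target in target plus uncatalysed product at the end, winter

The catalysed and uncatalysed steps each run first order in starting material and in reagent, and catalyst returns at each turn, so its concentration c stays at the charge. Control therefore changes hands at the crossover concentration c×, the constant of the uncatalysed step over that of the catalysed step: 27.6 µM. The target's share of the two products is c/(c + c×), and the charged 32 µM lies above c×, which gives 53.7 %.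

In noon, the target curve starts with a slope of 7.13 × 10⁻⁴ M s⁻¹. The noon curve bends near the lifetime of starting material against both steps with reagent as charged, 12.1 s. The first half-life of reagent by self-condensation alone, 65.1 s, is longer than that lifetime. The noon curve then runs toward a level of 0.00859 M, that share of the starting material charged. The feed in autumn and in winter lasts 30 s, longer than that lifetime, but at each moment both rates carry the same product of starting material and reagent. The reckoned share is thus a flat line at 53.7 % in each flask.

The forecast gives 53.7 % for autumn, 53.7 % for noon and 53.7 % for winter, each with a range of 53.5 % to 53.9 %, and answers all alike: the ratio holds “whatever the concentrations”. It rests on the same ratio as the reckoning above, so the two are one argument and not a check on each other.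

The simulation gives 53.7 % for autumn, 53.7 % for noon and 53.7 % for winter, so the answer is all alike. In autumn at 40.0 s, the catalysed step uses starting material 1.2 times as fast as the uncatalysed step, against c/c×, the selectivity factor, of 1.16, while 32.2 % of the starting material still stands at the end of autumn and 12 % at the end of noon.

For the neighbour of autumn with 1.3 × 10⁻⁴ M of catalyst, c× of 27.6 µM gives a share of 82.5 %. The computed result there is 82.5 %.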